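## Retrosynthetic overview

1. Target ⇒ acid ⇒ aldehyde (O-methylation, chlorite oxidation) ⇒ catalyst-controlled Diels–Alder of a ring-B 1-vinylcyclohexene with methacrolein. Ring A is formed last (C2–C3 and C4–C5; sets C4 and C5).
2. Diene ⇒ enol triflate + vinylstannane (C10–C1) ⇒ 2,2,3-trisubstituted cyclohexanone.
3. Ketone ⇒ alkylation (C9–C11, sets C9) of the (R)-2,3-dimethylcyclohexanone enolate with (R)-5-iodo-3-methylpentyl acetate. Ring B is bought as 2-methylcyclohexenone, and C8 is set by Cu-catalysed asymmetric conjugate methylation.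
4. Iodo acetate ⇒ 4-methyloxane + acetyl iodide. This is the key step: a catalytic enantioselective acylative C–O ring opening that forms the C15–OAc ester bond carried into the target and sets C13.
5. Ring order: B (purchased) → A (Diels–Alder).

Assumption: the SMILES stereodescriptors are taken at face value, i.e. (4S,5R,8R,9S,13S) in halimane numbering (C4 = ester-bearing carbon, C5 = ring-fusion CH, C10/C1 = alkene, C8 = CHMe, C9 = quaternary carbon, C11–C15 = side chain); H-5, 4-Me, 8-Me and 9-Me lie on one face, CO2Me and the side chain on the other. The catalyst antipodes in steps 1, 2 and 6 are chosen to give the stated configurations; for step 1 the sense of induction cannot be predicted and must be found by screening.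

## Route

Step 1
Reactants: 1 4-methyloxane; 2 acetyl iodide
Product: 4 (3R)-5-iodo-3-methylpentyl acetate, via 1-acetyl-4-methyloxan-1-ium iodide 3 (not isolated)
Conditions: 2 (1.0 equiv), 1 (1.5 equiv), chiral aryl-pyrrolidine squaramide H-bond donor (10 mol%), 4 Å MS, PhMe, −50 °C, 48 h
Reagents that add atoms: none
Why: Proposed new method: catalytic enantioselective acylative C–O scission of an unstrained cyclic ether, in which acetyl iodide O-acylates 1 (forming the acetate C–O bond of the target) to give ion pair 3, the squaramide holds the iodide while its arene packs against the chair oxonium (methyl locked equatorial, so the two O–CH2 bonds are enantiotopic and rigidly displayed), and SN2 delivery of the bound iodide to one of them sets C13; the closest known reactions are the racemic cleavage of tetrahydropyrans by acyl iodides and the squaramide-catalysed enantioselective opening of 3-substituted oxetanes by silyl bromides.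

Step 2
Reactants: 5 2-methylcyclohex-2-en-1-one
Product: 7 {[(3R)-2,3-dimethylcyclohex-1-en-1-yl]oxy}trimethylsilane, via dimethylaluminium enolate 6 (not isolated)
Conditions: Me3Al (1.4 equiv), CuTC (2 mol%), chiral biphenol phosphoramidite (4 mol%), Et2O, −30 °C; then TMSOTf (1.5 equiv), −30 °C → rt
Reagents that add atoms: trimethylaluminium (C[Al](C)C); trimethylsilyl trifluoromethanesulfonate (C[Si](C)(C)OS(=O)(=O)C(F)(F)F)
Why: Cu/phosphoramidite-catalysed asymmetric conjugate addition of methyl to the α-substituted enone sets C8 (3R) and gives a regiodefined aluminium enolate, which O-silylation fixes as the tetrasubstituted enol silane.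

Step 3
Reactants: 7 {[(3R)-2,3-dimethylcyclohex-1-en-1-yl]oxy}trimethylsilane; 4 (3R)-5-iodo-3-methylpentyl acetate
Product: 9 (3S)-5-[(1S,2R)-1,2-dimethyl-6-oxocyclohexyl]-3-methylpentyl acetate, via lithium enolate 8 (not isolated)
Conditions: MeLi (1.0 equiv), THF, 0 °C, 30 min; then 4 (1.3 equiv), DMPU (4 equiv), −40 °C → rt
Reagents that add atoms: none
Why: Enolate alkylation (SN2): MeLi cleaves the enol silane to the regiodefined tetrasubstituted lithium enolate, which is C-alkylated by the primary iodide on the face anti to the C8 methyl (held pseudoaxial by A1,2 strain), setting quaternary C9 with the side chain trans to 8-Me, while the acetate survives because Claisen acylation is slower than iodide displacement at or below room temperature.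

Step 4
Reactants: 9 (3S)-5-[(1S,2R)-1,2-dimethyl-6-oxocyclohexyl]-3-methylpentyl acetate
Product: 10 (3S)-5-[(1S,6R)-1,6-dimethyl-2-(trifluoromethanesulfonyloxy)cyclohex-2-en-1-yl]-3-methylpentyl acetate
Conditions: Tf2O (1.3 equiv), 2,6-di-tert-butyl-4-methylpyridine (1.5 equiv), CH2Cl2, 0 °C → rt
Reagents that add atoms: trifluoromethanesulfonic anhydride (O=S(=O)(OS(=O)(=O)C(F)(F)F)C(F)(F)F)
Why: Enol triflate formation under non-basic conditions gives a single regioisomer because only C5 carries α-hydrogens (C9 is quaternary), and these conditions are established for α-quaternary ketones in the presence of acetates.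

Step 5
Reactants: 10 (3S)-5-[(1S,6R)-1,6-dimethyl-2-(trifluoromethanesulfonyloxy)cyclohex-2-en-1-yl]-3-methylpentyl acetate
Product: 11 (3S)-5-[(1S,6R)-2-ethenyl-1,6-dimethylcyclohex-2-en-1-yl]-3-methylpentyl acetate
Conditions: CH2=CHSnBu3 (1.3 equiv), Pd(PPh3)4 (5 mol%), LiCl (3 equiv), THF, 65 °C
Reagents that add atoms: tributyl(vinyl)stannane (C=C[Sn](CCCC)(CCCC)CCCC)
Why: Stille cross-coupling of the enol triflate forms C10–C1 under neutral conditions that spare the acetate and touch no stereocentre.

Step 6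
Reactants: 11 (3S)-5-[(1S,6R)-2-ethenyl-1,6-dimethylcyclohex-2-en-1-yl]-3-methylpentyl acetate; 12 methacrolein
Product: 13 (1S,5S,6R,8aR)-5-[(3S)-5-acetoxy-3-methylpentyl]-1,5,6-trimethyl-1,2,3,5,6,7,8,8a-octahydronaphthalene-1-carbaldehyde
Conditions: 12 (3 equiv), triflimide-activated B-(o-tolyl) diphenylprolinol oxazaborolidine (20 mol%), CH2Cl2, −78 → −40 °C
Reagents that add atoms: none
Why: Chiral-Lewis-acid-catalysed Diels–Alder reaction: the s-cis-biased diene adds "ortho" (C4 to ring terminus C5, C3 to the vinyl CH2) and endo with respect to the formyl group (no bridging CH2 to disfavour it), and because the two diene faces are nearly isosteric (Me versus CH2R on C9) the catalyst-shielded enal face fixes C4 as S and, through the endo mode, C5 as R (H-5 cis to 4-Me and 9-Me).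

Step 7
Reactants: 13 (1S,5S,6R,8aR)-5-[(3S)-5-acetoxy-3-methylpentyl]-1,5,6-trimethyl-1,2,3,5,6,7,8,8a-octahydronaphthalene-1-carbaldehyde
Product: 14 (1S,5S,6R,8aR)-5-[(3S)-5-acetoxy-3-methylpentyl]-1,5,6-trimethyl-1,2,3,5,6,7,8,8a-octahydronaphthalene-1-carboxylic acid
Conditions: NaClO2, NaH2PO4, 2-methyl-2-butene, t-BuOH/H2O, rt
Reagents that add atoms: sodium chlorite ([Na+].[O-]Cl=O)
Why: Pinnick oxidation converts the non-enolisable α-quaternary aldehyde to the acid without touching the trisubstituted alkene (HOCl is scavenged) or the acetate, and no stereocentre can epimerise.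

Step 8
Reactants: 14 (1S,5S,6R,8aR)-5-[(3S)-5-acetoxy-3-methylpentyl]-1,5,6-trimethyl-1,2,3,5,6,7,8,8a-octahydronaphthalene-1-carboxylic acid
Product: 15 methyl (1S,5S,6R,8aR)-5-[(3S)-5-acetoxy-3-methylpentyl]-1,5,6-trimethyl-1,2,3,5,6,7,8,8a-octahydronaphthalene-1-carboxylate
Conditions: TMSCHN2, PhMe/MeOH (4:1), 0 °C → rt
Reagents that add atoms: (trimethylsilyl)diazomethane (C[Si](C)(C)C=[N+]=[N-])
Why: Esterification by O-alkylation of the carboxylate with TMS-diazomethane forms the methyl ester C–O bond regardless of the steric hindrance at the tertiary carboxyl and leaves the acetate intact.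

## Compound list

1 | 4-methyloxane (4-methyltetrahydropyran) | CC1CCOCC1 | starting material
2 | acetyl iodide | CC(=O)I | starting material
3 | 1-acetyl-4-methyloxan-1-ium iodide (catalyst-bound ion pair) | CC(=O)[O+]1CCC(C)CC1.[I-] | intermediate
4 | (3R)-5-iodo-3-methylpentyl acetate | CC(=O)OCC[C@@H](C)CCI | intermediate
5 | 2-methylcyclohex-2-en-1-one | CC1=CCCCC1=O | starting material
6 | dimethylaluminium (3R)-2,3-dimethylcyclohex-1-en-1-olate | C[C@@H]1CCCC(O[Al](C)C)=C1C | intermediate
7 | {[(3R)-2,3-dimethylcyclohex-1-en-1-yl]oxy}trimethylsilane | C[C@@H]1CCCC(O[Si](C)(C)C)=C1C | intermediate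
8 | lithium (3R)-2,3-dimethylcyclohex-1-en-1-olate | C[C@@H]1CCCC([O-])=C1C.[Li+] | intermediate
9 | (3S)-5-[(1S,2R)-1,2-dimethyl-6-oxocyclohexyl]-3-methylpentyl acetate | O=C1CCC[C@@H](C)[C@]1(C)CC[C@H](C)CCOC(C)=O | intermediate
10 | (3S)-5-[(1S,6R)-1,6-dimethyl-2-(trifluoromethanesulfonyloxy)cyclohex-2-en-1-yl]-3-methylpentyl acetate | O=S(=O)(OC1=CCC[C@@H](C)[C@]1(C)CC[C@H](C)CCOC(C)=O)C(F)(F)F | intermediate
11 | (3S)-5-[(1S,6R)-2-ethenyl-1,6-dimethylcyclohex-2-en-1-yl]-3-methylpentyl acetate | C=CC1=CCC[C@@H](C)[C@]1(C)CC[C@H](C)CCOC(C)=O | intermediate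
12 | methacrolein (2-methylprop-2-enal) | C=C(C)C=O | starting material
13 | (1S,5S,6R,8aR)-5-[(3S)-5-acetoxy-3-methylpentyl]-1,5,6-trimethyl-1,2,3,5,6,7,8,8a-octahydronaphthalene-1-carbaldehyde | O=C[C@@]1(C)CCC=C2[C@H]1CC[C@@H](C)[C@]2(C)CC[C@H](C)CCOC(C)=O | intermediate
14 | (1S,5S,6R,8aR)-5-[(3S)-5-acetoxy-3-methylpentyl]-1,5,6-trimethyl-1,2,3,5,6,7,8,8a-octahydronaphthalene-1-carboxylic acid | OC(=O)[C@@]1(C)CCC=C2[C@H]1CC[C@@H](C)[C@]2(C)CC[C@H](C)CCOC(C)=O | intermediate
15 | methyl (1S,5S,6R,8aR)-5-[(3S)-5-acetoxy-3-methylpentyl]-1,5,6-trimethyl-1,2,3,5,6,7,8,8a-octahydronaphthalene-1-carboxylate | COC(=O)[C@@]1(C)CCC=C2[C@H]1CC[C@@H](C)[C@]2(C)CC[C@H](C)CCOC(C)=O | target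

## Step count and risks

Total steps: 8. Longest linear sequence: 7 (steps 2–8 from 5); step 1 is a one-step side branch. Using methyl methacrylate directly in step 6 would save two steps, but it is too unreactive for the catalyst-controlled cycloaddition, and without catalyst control C5 cannot be defended.

The three steps most likely to fail:

Step 1 (the proposed new reaction). The risks are racemic background cleavage by free acetyl iodide, slow turnover at the low temperature needed, and an unknown level and sense of induction. The fallback uses known chemistry, takes C13 from the chiral pool, sets out from enol silane 7 and comes back at ketone 9. Compound 7 is converted to lithium enolate 8 as in step 3 and alkylated with commercial (R)-citronellyl bromide (THF/DMPU, Bu4NI cat.) to give (2S,3R)-2-[(3R)-3,7-dimethyloct-6-en-1-yl]-2,3-dimethylcyclohexan-1-one F1. RuCl3 (cat.)/NaIO4 cleavage of the trisubstituted alkene gives (4S)-6-[(1S,2R)-1,2-dimethyl-6-oxocyclohexyl]-4-methylhexanoic acid F2. Photochemical iododecarboxylation (PhI(OAc)2, I2, hν) gives (2S,3R)-2-[(3S)-5-iodo-3-methylpentyl]-2,3-dimethylcyclohexan-1-one F3, and KOAc/18-crown-6 in DMF displaces the iodide to give 9. The same material serves to assign the configuration of 4 made in step 1.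

Step 3. The risks are slow C-alkylation of a hindered tetrasubstituted enolate by an unactivated iodide, O-alkylation, and enolate attack on the acetate; any shortfall in the ee of 4 or 7 also appears here as hard-to-separate C13 epimers. The fallback replaces the SN2 step by an aldol C–C bond formation; it sets out from 4 and 7 and comes back at 9. Kornblum oxidation of 4 (DMSO, NaHCO3, 110 °C) gives (3R)-3-methyl-5-oxopentyl acetate F4. Mukaiyama aldol addition of 7 to it (TiCl4, CH2Cl2, −78 °C, again anti to the C8 methyl) gives (3R)-5-[(1R,2R)-1,2-dimethyl-6-oxocyclohexyl]-5-hydroxy-3-methylpentyl acetate F5 as both carbinol epimers (the ring descriptor changes, the geometry does not). Burgess dehydration, possible only towards C12, gives (3R,4E)-5-[(1R,2R)-1,2-dimethyl-6-oxocyclohexyl]-3-methylpent-4-en-1-yl acetate F6, and H2 over Pd/C gives 9.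

Step 6. The risks are the endo/exo ratio with an α-methyl enal, the regiochemistry at a diene flanked by a quaternary carbon, and full reliance on catalyst control of the diene face. The fallback replaces catalyst control by intramolecular delivery through an ester tether; it sets out from 11 and comes back at 15. K2CO3/MeOH gives (3S)-5-[(1S,6R)-2-ethenyl-1,6-dimethylcyclohex-2-en-1-yl]-3-methylpentan-1-ol F7. Methacryloyl chloride/Et3N gives (3S)-5-[(1S,6R)-2-ethenyl-1,6-dimethylcyclohex-2-en-1-yl]-3-methylpentyl 2-methylprop-2-enoate F8. A Lewis-acid-promoted intramolecular Diels–Alder reaction (MeAlCl2, CH2Cl2, 1–2 mM) gives the 11-membered (4S,5R,8R,9S,13S)-halim-1(10)-en-18,15-olide F9; the tether from the C9 side chain should deliver the dienophile to the side-chain face and hold the carbonyl endo, but closing an 11-membered ring this way is itself uncertain. NaOMe/MeOH opens the lactone to methyl (1S,5S,6R,8aR)-5-[(3S)-5-hydroxy-3-methylpentyl]-1,5,6-trimethyl-1,2,3,5,6,7,8,8a-octahydronaphthalene-1-carboxylate F10, and Ac2O/pyridine gives 15.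

## Further compounds

F1 | step 1 | (2S,3R)-2-[(3R)-3,7-dimethyloct-6-en-1-yl]-2,3-dimethylcyclohexan-1-one | O=C1CCC[C@@H](C)[C@]1(C)CC[C@H](C)CCC=C(C)C
F2 | step 1 | (4S)-6-[(1S,2R)-1,2-dimethyl-6-oxocyclohexyl]-4-methylhexanoic acid | O=C1CCC[C@@H](C)[C@]1(C)CC[C@H](C)CCC(=O)O
F3 | step 1 | (2S,3R)-2-[(3S)-5-iodo-3-methylpentyl]-2,3-dimethylcyclohexan-1-one | O=C1CCC[C@@H](C)[C@]1(C)CC[C@H](C)CCI
F4 | step 3 | (3R)-3-methyl-5-oxopentyl acetate | CC(=O)OCC[C@@H](C)CC=O
F5 | step 3 | (3R)-5-[(1R,2R)-1,2-dimethyl-6-oxocyclohexyl]-5-hydroxy-3-methylpentyl acetate (both C5 epimers) | O=C1CCC[C@@H](C)[C@]1(C)C(O)C[C@H](C)CCOC(C)=O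
F6 | step 3 | (3R,4E)-5-[(1R,2R)-1,2-dimethyl-6-oxocyclohexyl]-3-methylpent-4-en-1-yl acetate | O=C1CCC[C@@H](C)[C@]1(C)/C=C/[C@H](C)CCOC(C)=O
F7 | step 6 | (3S)-5-[(1S,6R)-2-ethenyl-1,6-dimethylcyclohex-2-en-1-yl]-3-methylpentan-1-ol | C=CC1=CCC[C@@H](C)[C@]1(C)CC[C@H](C)CCO
F8 | step 6 | (3S)-5-[(1S,6R)-2-ethenyl-1,6-dimethylcyclohex-2-en-1-yl]-3-methylpentyl 2-methylprop-2-enoate | C=CC1=CCC[C@@H](C)[C@]1(C)CC[C@H](C)CCOC(=O)C(C)=C
F9 | step 6 | (4S,5R,8R,9S,13S)-halim-1(10)-en-18,15-olide | O=C3[C@@]1(C)CCC=C2[C@H]1CC[C@@H](C)[C@]2(C)CC[C@H](C)CCO3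
F10 | step 6 | methyl (1S,5S,6R,8aR)-5-[(3S)-5-hydroxy-3-methylpentyl]-1,5,6-trimethyl-1,2,3,5,6,7,8,8a-octahydronaphthalene-1-carboxylate | COC(=O)[C@@]1(C)CCC=C2[C@H]1CC[C@@H](C)[C@]2(C)CC[C@H](C)CCO
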